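## The problem

The target 25 is a daucane-type hydroazulene. A cyclopentane (ring B: C4, C5, C8, C9, C10) is trans-fused to a cycloheptenone (ring A: C1–C7), numbered C1 (methyl-bearing alkene carbon), C2 (alkene CH), C3 (carbinol esterified with 4-hydroxybenzoic acid), C4 (fusion CH), C5 (fusion quaternary C-methyl), C6 (CH2), C7 (ketone), C8 (CHOH), C9 (CH2) and C10 (isopropyl carbinol). Five contiguous stereocenters must be set (C3 S, C4 S, C5 R, C8 R, C10 R in this numbering), two of them fully substituted. The C5 methyl and the C8 and C10 hydroxyls lie on one face (β); the C4 hydrogen and the C3 acyloxy group lie on the other (α). C8 is the only center that can be bought. It can direct the addition that creates C10 (1,3 across ring B) and the bond that creates its neighbour C5, and the C10 hydroxyl can in turn deliver hydride to C3. C4 has no directing group on the correct face and has to be set by protonation away from the three β substituents. The fragile features are the γ-acyloxy enone (an allylic aryl ester open to elimination and to ionisation by zerovalent palladium), the free phenol, and the tertiary C10 alcohol, which is β to C3 and will dehydrate or suffer retro-aldol cleavage whenever C3 is a ketone. Ring A carries oxygen at C7 and at C3, separated by C1–C2. This maps onto a three-carbon siloxyvinylcarbenoid (C6–C7–C1) and a four-carbon 2-alkoxydiene (C2–C3–C4–C5) whose far alkene is the C4=C5 bond of a cyclopentene, so cyclopropanation at C2=C3 followed by a divinylcyclopropane Cope shift closes ring A and creates C5 in one operation.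

## Retrosynthesis

**25 from 24.** No skeletal bond is cut. The phenol and the C8 hydroxyl are both carried as tert-butyldimethylsilyl ethers in 24, so one fluoride treatment ends the synthesis. An acetate or benzyl ether on the phenol would need base or hydrogen, neither welcome beside the allylic aryl ester and the enone. The forward step must only spare the C3 ester and the tertiary alcohol.

**24 from 23.** The C1=C2 alkene is traced to the allyl β-keto ester 23, in which C1 is quaternary (methyl and allyloxycarbonyl). Compared with desaturating a plain C7 ketone, this fixes the site: after loss of CO2 palladium sits on C1 and can lose hydride only toward C2 or the methyl. It also lets the C1 methyl enter by alkylation of a β-keto ester. The forward reaction is a palladium-mediated decarboxylative dehydrogenation that must tolerate the C3 ester.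

**23 from 19 and 22.** The ester C–O bond is cut to the diol 19 and the silylated acid 22, which comes from 4-hydroxybenzoic acid 20 through the bis-silyl compound 21. Acylating before the enone is formed keeps the C3 hydroxyl from ever being an allylic alcohol in the presence of a palladium hydride. The forward reaction must select the secondary C3 hydroxyl over the tertiary C10 hydroxyl, which sterics ensure.

**19 from 18, 17 and 16.** The C3–H bond is cut to ketone 18, whose free C10 hydroxyl can deliver hydride internally. This both sets C3 and distinguishes the C3 ketone from the C7 ketone, which no external hydride would do. 18 comes from its triethylsilyl ether 17, and 17 from the ethyl enol ether 16 by hydrolysis, the step that installs the C4 hydrogen. The order is dictated by the functionality: the enol ether is hydrolysed while C10 is still silylated (a free tertiary allylic alcohol next to an enol ether ionises to the enone), and the silyl group is removed only then.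

**16 from 15 and 14.** The C1–CH3 bond is cut to β-keto ester 15, and 15 is the desilylated form of the silyl enol ether 14. Methylation at this stage needs only carbonate, and it is done before C3 becomes a ketone so that base never meets the β-oxy ketone.

**14 from 9 and 12 (through 13).** The bonds C1–C2 and C5–C6 are cut, which opens ring A and removes the C5 stereocenter. The precursors are the cyclopentenyl 2-ethoxydiene 9, carrying all of ring B with C8 and C10 in place, and the siloxyvinyl diazoacetate 12. Cuts through C3–C4 or C4–C5 would leave ring B unmade or make both rings in one untested event. This cut delivers the two ring A oxygens differentiated (silyl enol ether of a β-keto ester at C7, alkyl enol ether at C3) and asks the key step to control a single stereocenter. The forward reaction is cyclopropanation of the enol ether to the cis-divinylcyclopropane 13 followed by Cope rearrangement; it must find the terminal alkene and bond C6 to C5 on the face away from the C8 silyl ether.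

**9 from 8, 7, 5 and 6.** The O–Si bond gives alcohol 8, the C10–isopropyl bond gives dienone 7, and the C3–C4 bond gives bromoenone 5 and stannane 6. Coupling before the isopropyl addition keeps the Stille step on a flat, activated α-bromoenone, not on a bromide wedged between a quaternary carbinol and a methyl-bearing carbon. The addition must then occur anti to the C8 silyl ether.

**5 from 3, 2 and 1 (through 4).** The C4–Br bond is cut to enone 3 (via dibromide 4), and the C5–CH3 bond to the commercial enone 1 through enol silane 2. Conjugate methylation with silyl trapping and re-oxidation is the shortest way to put a β-methyl on the silyloxy enone without touching C8.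

**12 from 11 and 10.** The enol silyl ether and the diazo group are removed in turn, leading to allyl acetoacetate 10 by way of the diazo ketoester 11. The allyl ester is carried from the start because it is the handle for the decarboxylative dehydrogenation.

## Roads not taken

**Alternative 1:** Ring A would be cut at C3–C4 and C5–C6 and closed by a (5+2) cycloaddition. The oxidopyrylium generated from pyranone A1 adds across the alkene of the menthyloxy butenolide A2 to give the oxygen-bridged adduct A3. Its merit is considerable: A3 already holds the C7 ketone, the C1 methyl, the C1=C2 alkene and the C3 oxygen with the right configuration, and the bridge can be cut reductively at C6 with SmI2. In this respect it is clearly ahead of the chosen plan, which spends six steps after its key step on ring A. The weak points lie elsewhere. The dipolarophile is a β-methyl butenolide, a trisubstituted alkene that must form the quaternary C5 with the correct regiochemistry. The adduct is cis at C4/C5 and needs an epimerisation at C4. Above all, ring B does not exist: C9 and the isopropyl group must be added to the lactone carbons, the five-membered ring closed, and C8 and C10 set late in a crowded bicycle. The chosen plan sets against this a ring B complete with two stereocenters before the key step and a sequence after it that consists only of functional-group adjustments.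

**Alternative 2:** Both rings would be cut at once, at C4–C5 and C1–C2. In the forward step the oxyallyl cation generated from the acyclic chloroketone A4 adds to its tethered siloxydiene and gives the trans-fused bicycle A5. No other route builds as much in one step (two rings, two bonds, the C4 and C5 centers), and A5 holds C3 as a ketone and C7 as an enol silane, so fewer steps would follow than in the chosen plan. That advantage is real. Against it stands A4 itself: a linear compound with the tertiary C10 carbinol and C8 set without cyclic control, and a geometrically defined trisubstituted siloxydiene with an inward methyl. The cycloaddition must form a quaternary center at a diene terminus with facial control from acyclic stereocenters, and the β-silyloxy ketone invites elimination under ionising conditions. The enol silane in A5 also points toward C6, so the C1=C2 alkene still needs a separate desaturation. The chosen plan offers a key step in which only one stereocenter is at stake, and a precursor made in six steps from a commercial enone.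

**Alternative 3:** Here the C4–C5 fusion bond is cut. Protonation of the alkenyl group on the cyclobutanol A6 gives a tertiary cation at C5, C4 migrates to it with ring expansion, and the cyclopentanone A7 results. Its strength is that the C4/C5 relationship follows from a stereospecific 1,2-shift with retention at C4, and that C3 is set early as a propargylic carbinol. In this one respect it is better than the chosen plan, where C4 depends on a kinetic protonation. Its weaknesses are step economy and risk: the key step makes one bond and one ring, the seven-membered ring remains to be closed between C7 and C1, and the C8 ketone must later be reduced to the β alcohol at a neopentyl position. The acid needed for the shift threatens the tertiary silyl ether on the cyclobutane and the propargylic silyl ether, and the cation can simply lose a proton. The chosen plan answers with the option of equilibrating C4 next to the C3 ketone and with a much shorter route to its key-step precursor.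

Key step: step 9

Assumption: the enantiomer of the catalyst that reinforces the facial bias of diene 9 is taken to be Rh2(S-PTAD)4, dirhodium tetrakis[(S)-(1-adamantyl)(N-phthalimido)acetate]; should the pair prove mismatched, Rh2(R-PTAD)4 takes its place with nothing else changed.

Notation: the atom labels C1–C10 defined in the first section are used for every intermediate; β is the face of the C5 methyl, α the face of the C4 hydrogen.

## Route

Step 1
Reactants: 1 (R)-4-(tert-butyldimethylsilyloxy)cyclopent-2-en-1-one
Product: 2 tert-butyl(dimethyl){[(1R,2R)-2-methyl-4-(trimethylsilyloxy)cyclopent-3-en-1-yl]oxy}silane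
Conditions: Me2CuLi (from MeLi, CuI), TMSCl, THF, −78 °C; Et3N, then aq. NaHCO3
Reagents that add atoms: lithium dimethylcuprate, C[Cu-]C.[Li+]; chlorotrimethylsilane, C[Si](C)(C)Cl
Why: Conjugate addition of the Gilman cuprate occurs anti to the C8 silyloxy group, and chlorotrimethylsilane traps the enolate on oxygen so that the C10–C4 enol silane is obtained regiodefined; the new methine at C5 is made planar again in step 2, so its configuration does not matter.

Step 2
Reactants: 2 tert-butyl(dimethyl){[(1R,2R)-2-methyl-4-(trimethylsilyloxy)cyclopent-3-en-1-yl]oxy}silane
Product: 3 (R)-4-(tert-butyldimethylsilyloxy)-3-methylcyclopent-2-en-1-one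
Conditions: Pd(OAc)2 (10 mol%), O2 (1 atm), DMSO, 25 °C
Reagents that add atoms: none
Why: Saegusa–Ito oxidation: divalent palladium binds C4 on the face anti to the C5 methyl, which is the face of the C5 hydrogen, so syn β-hydride elimination restores the C4=C5 alkene now carrying the methyl; oxygen returns the palladium to the divalent state.

Step 3
Reactants: 3 (R)-4-(tert-butyldimethylsilyloxy)-3-methylcyclopent-2-en-1-one
Product: 5 (R)-2-bromo-4-(tert-butyldimethylsilyloxy)-3-methylcyclopent-2-en-1-one, via dibromide 4 (not isolated)
Conditions: Br2, CH2Cl2, 0 °C; then Et3N, 0 → 25 °C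
Reagents that add atoms: bromine, BrBr
Why: Bromine adds across the enone alkene and triethylamine removes the acidic C4 hydrogen with loss of the C5 bromide (addition–elimination α-bromination of an enone), a sequence that works for β-alkyl cyclopentenones; the amine also keeps HBr away from the silyl ether.

Step 4
Reactants: 5 (R)-2-bromo-4-(tert-butyldimethylsilyloxy)-3-methylcyclopent-2-en-1-one; 6 tributyl(1-ethoxyvinyl)stannane
Product: 7 (R)-4-(tert-butyldimethylsilyloxy)-2-(1-ethoxyethenyl)-3-methylcyclopent-2-en-1-one
Conditions: Pd(PPh3)4 (5 mol%), CuI (10 mol%), DMF, 60 °C; chromatography on K2CO3-treated silica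
Reagents that add atoms: none
Why: Stille coupling: the α-bromoenone is a flat, activated partner for oxidative addition and CuI speeds transfer of the α-substituted vinyl group from tin, so the C3–C4 bond is made before C10 becomes a crowded quaternary carbon. Base-treated silica protects the enol ether from hydrolysis to the methyl ketone.

Step 5
Reactants: 7 (R)-4-(tert-butyldimethylsilyloxy)-2-(1-ethoxyethenyl)-3-methylcyclopent-2-en-1-one
Product: 8 (1R,4R)-4-(tert-butyldimethylsilyloxy)-2-(1-ethoxyethenyl)-3-methyl-1-(propan-2-yl)cyclopent-2-en-1-ol
Conditions: i-PrMgCl, CeCl3, THF, −78 °C; pH 7 buffer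
Reagents that add atoms: isopropylmagnesium chloride, CC(C)[Mg]Cl
Why: Organocerium 1,2-addition: the weakly basic cerium reagent adds to the carbonyl without enolisation toward C9 (which would expel the C8 silyloxy group) and without hydride transfer. C10 is set by attack on the face opposite the C8 silyl ether, the usual course for 4-silyloxycyclopentenones, so the new hydroxyl is cis to the C8 oxygen.

Step 6
Reactants: 8 (1R,4R)-4-(tert-butyldimethylsilyloxy)-2-(1-ethoxyethenyl)-3-methyl-1-(propan-2-yl)cyclopent-2-en-1-ol
Product: 9 tert-butyl{[(1R,4R)-3-(1-ethoxyethenyl)-2-methyl-4-(propan-2-yl)-4-(triethylsilyloxy)cyclopent-2-en-1-yl]oxy}dimethylsilane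
Conditions: TESOTf, 2,6-lutidine, CH2Cl2, −78 → 0 °C
Reagents that add atoms: triethylsilyl trifluoromethanesulfonate, CC[Si](CC)(CC)OS(=O)(=O)C(F)(F)F
Why: A silyl triflate with a hindered pyridine base silylates tertiary alcohols; the hydroxyl must be masked because the carbenoid of step 9 would insert into O–H. Triethylsilyl is chosen to outlast the fluoride of step 10 and the acid of step 12 and still leave before the secondary tert-butyldimethylsilyl ether.

Step 7
Reactants: 10 allyl acetoacetate
Product: 11 allyl 2-diazo-3-oxobutanoate
Conditions: p-ABSA, Et3N, MeCN, 0 → 25 °C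
Reagents that add atoms: 4-acetamidobenzenesulfonyl azide, CC(=O)Nc1ccc(cc1)S(=O)(=O)N=[N+]=[N-]
Why: Regitz diazo transfer to the active methylene of a β-keto ester.

Step 8
Reactants: 11 allyl 2-diazo-3-oxobutanoate
Product: 12 allyl 2-diazo-3-(tert-butyldimethylsilyloxy)but-3-enoate
Conditions: TBSOTf, Et3N, CH2Cl2, 0 °C
Reagents that add atoms: tert-butyldimethylsilyl trifluoromethanesulfonate, CC(C)(C)[Si](C)(C)OS(=O)(=O)C(F)(F)F
Why: Soft enolisation of the acetyl group and O-silylation gives the 2-siloxyvinyl diazoacetate, the standard entry to this class of vinylcarbenoid precursors; the diazo group is inert to silyl triflate and amine.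

Step 9
Reactants: 9 tert-butyl{[(1R,4R)-3-(1-ethoxyethenyl)-2-methyl-4-(propan-2-yl)-4-(triethylsilyloxy)cyclopent-2-en-1-yl]oxy}dimethylsilane; 12 allyl 2-diazo-3-(tert-butyldimethylsilyloxy)but-3-enoate
Product: 14 allyl ester of the ring A/ring B cycloheptadiene (C1=C7 bearing the ester at C1 and OTBS at C7; C3=C4 bearing OEt at C3; C5 methyl β; C8 OTBS β; C10 OTES β; isopropyl α), via cis-divinylcyclopropane 13 (not isolated)
Conditions: Rh2(S-PTAD)4 (2 mol%), 12 (2.5 equiv, slow addition), hexane, 0 → 25 °C; then PhMe, 110 °C
Reagents that add atoms: none
Why: The dirhodium tetracarboxylate turns 12 into a donor/acceptor vinylcarbenoid whose carbene carbon (C1) adds to the terminal CH2 (C2) of the 1,1-disubstituted ethyl enol ether of 9, giving cyclopropane 13 with the siloxyvinyl and cyclopentenyl groups cis. On heating, 13 undergoes the Cope rearrangement through the boat transition state in which both alkenes lie over the three-membered ring: C5–C6 forms, C1–C3 breaks, and ring A closes by (3,3) sigmatropic ring expansion of the cyclopropane to the cyclohepta-1,4-diene. The closest known reaction type is the tandem cyclopropanation/Cope rearrangement of 2-siloxyvinyl diazoacetates with 2-oxygenated dienes (formal (4+3) cycloaddition). C5 is the only stereocenter that survives; its configuration follows from the face of the C4=C5 alkene that C6 reaches, which should be the α face, away from the adjacent C8 silyl ether, since C10 carries a group on each face and cannot discriminate. That face is fixed by the configuration of 13, so the chiral phthalimido-carboxylate catalyst is used to reinforce the substrate bias in the cyclopropanation; this ligand class, unlike the arylsulfonylprolinates such as Rh2(S-DOSP)4, gives useful induction with 2-siloxyvinyl carbenoids. Site selectivity rests on the enol ether being far more nucleophilic and accessible than the tetrasubstituted ring alkene, the 2-siloxy group suppresses reaction at the vinylogous carbon, and a hydrocarbon solvent disfavours heterolytic opening of the donor–acceptor cyclopropane. Heating is needed because the C5 methyl points inward in the boat and C5 is fully substituted; 12 is added slowly in excess to a concentrated solution of 9 so that bimolecular capture outruns attack of the carbenoid on its own allyl group.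

Step 10
Reactants: 14 allyl ester of the ring A/ring B cycloheptadiene
Product: 15 allyl β-keto ester (C7 ketone; C1 bearing H and allyloxycarbonyl; C3=C4 ethyl enol ether; C8 OTBS and C10 OTES retained)
Conditions: Bu4NF (1.1 equiv), AcOH (1.1 equiv), THF, −40 → 0 °C
Reagents that add atoms: none
Why: The silyl enol ether of a β-keto ester is a vinylogous silyl ester and is cleaved by fluoride far faster than alkyl silyl ethers; acetic acid protonates the enolate as it forms, and the ethyl enol ether does not hydrolyse under these nearly neutral conditions.

Step 11
Reactants: 15 allyl β-keto ester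
Product: 16 C1-methylated allyl β-keto ester (C1 bearing methyl and allyloxycarbonyl, both epimers; C3=C4 ethyl enol ether)
Conditions: MeI, K2CO3, acetone, 25 °C
Reagents that add atoms: iodomethane, CI
Why: C-alkylation of a β-keto ester enolate with a soft electrophile; C1 is the only acidic position. Its configuration is irrelevant because C1 becomes trigonal in step 17, and the methylation is done while C3 is still an enol ether so that no base meets a C3 ketone with the C10 oxygen in the β position.

Step 12
Reactants: 16 C1-methylated allyl β-keto ester
Product: 17 trans-fused C3,C7-diketone (C4 H α; C10 OTES; C8 OTBS; C1 methyl and allyloxycarbonyl)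
Conditions: oxalic acid, THF/H2O, 0 °C
Reagents that add atoms: water, O
Why: Acid hydrolysis of the enol ether: C4 is protonated, water adds to the C3 oxocarbenium ion and ethanol leaves. The proton should arrive on the α face because the β face of C4 is flanked by the angular methyl and both silyloxy groups, which gives the trans ring fusion; C10 stays silylated here because a free tertiary allylic alcohol next to the enol ether would ionise to the conjugated enone (Stork–Danheiser-type transposition).

Step 13
Reactants: 17 trans-fused C3,C7-diketone
Product: 18 β-hydroxy ketone (C10 OH free; C3 and C7 ketones; C8 OTBS)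
Conditions: HF·pyridine, pyridine, THF, 0 °C
Reagents that add atoms: none
Why: Buffered HF·pyridine removes triethylsilyl ethers faster than tert-butyldimethylsilyl ethers, and the C8 ether is neopentylic as well; the medium is mildly acidic, so the β-hydroxy ketone meets neither base (retro-aldol) nor strong acid (dehydration).

Step 14
Reactants: 18 β-hydroxy ketone
Product: 19 anti-1,3-diol (C3 OH α; C10 OH β; C7 ketone; C8 OTBS; allyl ester)
Conditions: Me4NBH(OAc)3, MeCN/AcOH, −30 °C
Reagents that add atoms: none
Why: Evans–Saksena reduction: the C10 hydroxyl exchanges onto boron and hydride is delivered internally to the β face of the C3 carbonyl, which sets the C3 hydroxyl α (1,3-anti). Triacetoxyborohydride does not reduce ketones that lack such a hydroxyl, so the C7 ketone is left alone.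

Step 15
Reactants: 20 4-hydroxybenzoic acid
Product: 22 4-(tert-butyldimethylsilyloxy)benzoic acid, via bis-silyl compound 21 (not isolated)
Conditions: TBSCl (2.5 equiv), imidazole, DMF, 25 °C; then AcOH/THF/H2O, 25 °C
Reagents that add atoms: tert-butyldimethylsilyl chloride, CC(C)(C)[Si](C)(C)Cl
Why: Exhaustive silylation followed by selective hydrolysis of the far more labile silyl ester leaves the aryl silyl ether; a standard protection of hydroxybenzoic acids.

Step 16
Reactants: 19 anti-1,3-diol; 22 4-(tert-butyldimethylsilyloxy)benzoic acid
Product: 23 C3 4-(tert-butyldimethylsilyloxy)benzoate of 19 (C10 OH free; C8 OTBS; allyl β-keto ester)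
Conditions: DCC, DMAP, CH2Cl2, 0 → 25 °C
Reagents that add atoms: none
Why: Steglich esterification; only the secondary C3 hydroxyl is acylated, since C10 is tertiary and C8 silylated. Crude 19 is used at once so that the C1 epimer whose allyl ester is cis to the C3 hydroxyl has no time to lactonise.

Step 17
Reactants: 23 C3 4-(tert-butyldimethylsilyloxy)benzoate
Product: 24 bis-silyl enone (C1=C2 with C1 methyl; C7 ketone; C3 silyloxybenzoate α; C8 OTBS; C10 OH)
Conditions: Pd(OAc)2 (10 mol%), dppe (10 mol%), MeCN, 80 °C
Reagents that add atoms: none
Why: Palladium-mediated decarboxylative dehydrogenation of an allyl β-keto ester: zerovalent palladium ionises the allyl ester, CO2 is lost, and the C1 palladium enolate undergoes β-hydride elimination toward C2 to give the conjugated trisubstituted C1=C2 alkene with release of propene. Acetonitrile and a bidentate phosphine favour this path over allylation or protonation, and both C1 epimers converge.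

Step 18
Reactants: 24 bis-silyl enone
Product: 25 CNP0199397.1, the target (C3 4-hydroxybenzoate α; C4 H α; C5 methyl β; C8 OH β; C10 OH β)
Conditions: HF·pyridine, THF/pyridine, 0 → 25 °C
Reagents that add atoms: none
Why: Fluoride cleaves the aryl and the secondary alkyl silyl ether in one operation under mildly acidic conditions that do not threaten the allylic aryl ester, the enone or the tertiary alcohol.

## Compound list

1 | (R)-4-(tert-butyldimethylsilyloxy)cyclopent-2-en-1-one | O=C1C=C[C@H](O[Si](C)(C)C(C)(C)C)C1 | starting material
2 | tert-butyl(dimethyl){[(1R,2R)-2-methyl-4-(trimethylsilyloxy)cyclopent-3-en-1-yl]oxy}silane (methyl trans to OTBS) | C[C@@H]1C=C(O[Si](C)(C)C)C[C@H]1O[Si](C)(C)C(C)(C)C | intermediate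
3 | (R)-4-(tert-butyldimethylsilyloxy)-3-methylcyclopent-2-en-1-one | CC1=CC(=O)C[C@H]1O[Si](C)(C)C(C)(C)C | intermediate
4 | (4R)-2,3-dibromo-4-(tert-butyldimethylsilyloxy)-3-methylcyclopentan-1-one (trans-dibromide, mixture at the two new centers) | CC1(Br)C(Br)C(=O)C[C@H]1O[Si](C)(C)C(C)(C)C | intermediate
5 | (R)-2-bromo-4-(tert-butyldimethylsilyloxy)-3-methylcyclopent-2-en-1-one | CC1=C(Br)C(=O)C[C@H]1O[Si](C)(C)C(C)(C)C | intermediate
6 | tributyl(1-ethoxyvinyl)stannane | CCCC[Sn](CCCC)(CCCC)C(=C)OCC | starting material
7 | (R)-4-(tert-butyldimethylsilyloxy)-2-(1-ethoxyethenyl)-3-methylcyclopent-2-en-1-one | C=C(OCC)C1=C(C)[C@H](O[Si](C)(C)C(C)(C)C)CC1=O | intermediate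
8 | (1R,4R)-4-(tert-butyldimethylsilyloxy)-2-(1-ethoxyethenyl)-3-methyl-1-(propan-2-yl)cyclopent-2-en-1-ol (OH cis to OTBS) | C=C(OCC)C1=C(C)[C@H](O[Si](C)(C)C(C)(C)C)C[C@@]1(O)C(C)C | intermediate
9 | tert-butyl{[(1R,4R)-3-(1-ethoxyethenyl)-2-methyl-4-(propan-2-yl)-4-(triethylsilyloxy)cyclopent-2-en-1-yl]oxy}dimethylsilane | C=C(OCC)C1=C(C)[C@H](O[Si](C)(C)C(C)(C)C)C[C@@]1(O[Si](CC)(CC)CC)C(C)C | intermediate
10 | allyl acetoacetate | C=CCOC(=O)CC(C)=O | starting material
11 | allyl 2-diazo-3-oxobutanoate | C=CCOC(=O)C(=[N+]=[N-])C(C)=O | intermediate
12 | allyl 2-diazo-3-(tert-butyldimethylsilyloxy)but-3-enoate | C=CCOC(=O)C(=[N+]=[N-])C(=C)O[Si](C)(C)C(C)(C)C | intermediate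
13 | allyl (1R,2R)-2-ethoxy-1-[1-(tert-butyldimethylsilyloxy)ethenyl]-2-[cyclopentenyl of 9]cyclopropane-1-carboxylate (the two alkenyl groups cis) | C=CCOC(=O)[C@]1(C(=C)O[Si](C)(C)C(C)(C)C)C[C@@]1(OCC)C2=C(C)[C@H](O[Si](C)(C)C(C)(C)C)C[C@@]2(O[Si](CC)(CC)CC)C(C)C | intermediate
14 | bicyclic cycloheptadiene: allyl ester at C1, C1=C7 with C7 OTBS, C3=C4 with C3 OEt, C5 methyl β, C8 OTBS β, C10 OTES β and isopropyl α | C=CCOC(=O)C1=C(O[Si](C)(C)C(C)(C)C)C[C@@]2(C)[C@H](O[Si](C)(C)C(C)(C)C)C[C@@](O[Si](CC)(CC)CC)(C(C)C)C2=C(OCC)C1 | intermediate
15 | allyl β-keto ester: C7 ketone, C1 H, C3=C4 ethyl enol ether, C8 OTBS, C10 OTES (C1 not defined, enolisable) | C=CCOC(=O)C1CC(OCC)=C2[C@@](C)(CC1=O)[C@H](O[Si](C)(C)C(C)(C)C)C[C@@]2(O[Si](CC)(CC)CC)C(C)C | intermediate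
16 | C1-methylated allyl β-keto ester, C3=C4 ethyl enol ether (both C1 epimers) | C=CCOC(=O)C1(C)CC(OCC)=C2[C@@](C)(CC1=O)[C@H](O[Si](C)(C)C(C)(C)C)C[C@@]2(O[Si](CC)(CC)CC)C(C)C | intermediate
17 | trans-fused C3,C7-diketone: C4 H α, C10 OTES, C8 OTBS (both C1 epimers) | C=CCOC(=O)C1(C)CC(=O)[C@@H]2[C@@](C)(CC1=O)[C@H](O[Si](C)(C)C(C)(C)C)C[C@@]2(O[Si](CC)(CC)CC)C(C)C | intermediate
18 | β-hydroxy ketone: C10 OH β, C3 and C7 ketones, C8 OTBS (both C1 epimers) | C=CCOC(=O)C1(C)CC(=O)[C@@H]2[C@@](C)(CC1=O)[C@H](O[Si](C)(C)C(C)(C)C)C[C@@]2(O)C(C)C | intermediate
19 | anti-1,3-diol: C3 OH α, C10 OH β, C7 ketone, C8 OTBS (both C1 epimers) | C=CCOC(=O)C1(C)C[C@H](O)[C@@H]2[C@@](C)(CC1=O)[C@H](O[Si](C)(C)C(C)(C)C)C[C@@]2(O)C(C)C | intermediate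
20 | 4-hydroxybenzoic acid | OC(=O)c1ccc(O)cc1 | starting material
21 | tert-butyldimethylsilyl 4-(tert-butyldimethylsilyloxy)benzoate | CC(C)(C)[Si](C)(C)OC(=O)c1ccc(O[Si](C)(C)C(C)(C)C)cc1 | intermediate
22 | 4-(tert-butyldimethylsilyloxy)benzoic acid | OC(=O)c1ccc(O[Si](C)(C)C(C)(C)C)cc1 | intermediate
23 | C3 4-(tert-butyldimethylsilyloxy)benzoate of 19 (both C1 epimers) | C=CCOC(=O)C1(C)C[C@H](OC(=O)c2ccc(O[Si](C)(C)C(C)(C)C)cc2)[C@@H]2[C@@](C)(CC1=O)[C@H](O[Si](C)(C)C(C)(C)C)C[C@@]2(O)C(C)C | intermediate
24 | bis-silyl enone: target with the phenol and the C8 hydroxyl as tert-butyldimethylsilyl ethers | CC1=C[C@H](OC(=O)c2ccc(O[Si](C)(C)C(C)(C)C)cc2)[C@@H]2[C@@](C)(CC1=O)[C@H](O[Si](C)(C)C(C)(C)C)C[C@@]2(O)C(C)C | intermediate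
25 | CNP0199397.1 (C3 S, C4 S, C5 R, C8 R, C10 R) | CC1=C[C@H](OC(=O)c2ccc(O)cc2)[C@@H]2[C@@](C)(CC1=O)[C@H](O)C[C@@]2(O)C(C)C | target

## Step count and risks

Total step count: 18. Longest linear sequence: 15 steps (1 to 25 through steps 1–6, 9–14 and 16–18).

**Step 9 (key step).** The most likely failure is that the sigmatropic step does not keep pace with other fates of cyclopropane 13. The C5 methyl points inward in the boat, C5 is fully substituted, and the α substituent of C10 (isopropyl) is pressed against the C7 silyloxy group. Heterolytic opening of the donor–acceptor cyclopropane and closure to five-membered rings, bonding on the face syn to the C8 silyl ether, or capture of the carbenoid by its own allyl group can then take over. The fallback moves the carbenoid reaction one stage earlier, where C10 is still a flat carbonyl, C5 is the electrophilic β carbon of an enone matched to the nucleophilic terminus C6, and only C8 differentiates the faces. It sets out from dienone 7, which is combined with 12 under the same catalyst to give the cis-divinylcyclopropane F1 (not isolated) and from it the cycloheptadiene ketone F2. Organocerium addition of the isopropyl group to the vinylogous ester carbonyl of F2, anti to the C8 silyl ether and the angular methyl, gives the tertiary alcohol F3, and silylation with TESOTf and 2,6-lutidine returns to the route at 14. The price is that the isopropyl addition must then distinguish the C10 ketone from the allyl ester.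

**Step 5.** What may go wrong is enolisation toward C9 with loss of the C8 silyloxy group, hydride transfer from the secondary Grignard reagent, or attack on both faces; the product is also a tertiary allylic alcohol beside a dienol ether and ionises easily. The fallback reverses the order of coupling and addition and uses a nucleophile without a transferable hydride. It sets out from bromoenone 5: isopropenylmagnesium bromide with CeCl3 gives the isopropenyl carbinol F4, hydrogenation of the 1,1-disubstituted alkene with RhCl(PPh3)3 and H2 gives the isopropyl carbinol F5, and TESOTf gives the triethylsilyl ether F6. Stille coupling of F6 with 6 (Pd(PPh3)4, CuI, LiCl, DMF, 80 °C) returns to the route at 9.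

**Step 12.** What may go wrong is protonation of C4 on the β face, which gives the cis ring fusion, or acid-induced loss of the C10 oxygen. The fallback abandons kinetic protonation for thermodynamic control as a separate operation. It sets out from 16; if hydrolysis gives the cis-fused C4 epimer F7, this is isolated and equilibrated through its enol with DBU in toluene while C10 is still silylated, so that retro-aldol cleavage is impossible. The trans isomer is expected to prevail because the cis isomer forces C3 and ring A onto the face of the isopropyl group. The fallback returns to the route at 17.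

**Step 17.** What may go wrong is diversion of the palladium enolate (protonation to the saturated ketone, allylation at C1, hydride loss from the methyl to the exocyclic alkene) or ionisation of the newly formed allylic aryl ester by zerovalent palladium. The fallback separates decarboxylation from desaturation. It sets out from 23: Pd(PPh3)4 with morpholine in THF removes the allyl group and gives the β-keto acid F8 (not isolated), which loses CO2 on warming to the C1-methyl ketone F9. Dehydrogenation of F9 with IBX in DMSO at 70 °C can only proceed toward C2, because C5 on the other side of the ketone is quaternary, and returns to the route at 24.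

## Further compounds

F1 | step 9 | cis-divinylcyclopropane from 7 and 12 (C10 ketone; same cyclopropane configuration as 13) | C=CCOC(=O)[C@]1(C(=C)O[Si](C)(C)C(C)(C)C)C[C@@]1(OCC)C2=C(C)[C@H](O[Si](C)(C)C(C)(C)C)CC2=O
F2 | step 9 | cycloheptadiene of type 14 with a C10 ketone (vinylogous ester with the C3=C4 enol ether) | C=CCOC(=O)C1=C(O[Si](C)(C)C(C)(C)C)C[C@@]2(C)[C@H](O[Si](C)(C)C(C)(C)C)CC(=O)C2=C(OCC)C1
F3 | step 9 | C10 tertiary alcohol corresponding to 14 (OH β, isopropyl α) | C=CCOC(=O)C1=C(O[Si](C)(C)C(C)(C)C)C[C@@]2(C)[C@H](O[Si](C)(C)C(C)(C)C)C[C@@](O)(C(C)C)C2=C(OCC)C1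
F4 | step 5 | (1R,4R)-2-bromo-4-(tert-butyldimethylsilyloxy)-3-methyl-1-(prop-1-en-2-yl)cyclopent-2-en-1-ol | CC1=C(Br)[C@](O)(C(C)=C)C[C@H]1O[Si](C)(C)C(C)(C)C
F5 | step 5 | (1R,4R)-2-bromo-4-(tert-butyldimethylsilyloxy)-3-methyl-1-(propan-2-yl)cyclopent-2-en-1-ol | CC1=C(Br)[C@](O)(C(C)C)C[C@H]1O[Si](C)(C)C(C)(C)C
F6 | step 5 | triethylsilyl ether of F5 | CC1=C(Br)[C@](O[Si](CC)(CC)CC)(C(C)C)C[C@H]1O[Si](C)(C)C(C)(C)C
F7 | step 12 | C4 epimer of 17 (cis-fused diketone, C4 H β) | C=CCOC(=O)C1(C)CC(=O)[C@H]2[C@@](C)(CC1=O)[C@H](O[Si](C)(C)C(C)(C)C)C[C@@]2(O[Si](CC)(CC)CC)C(C)C
F8 | step 17 | β-keto acid from deallylation of 23 | OC(=O)C1(C)C[C@H](OC(=O)c2ccc(O[Si](C)(C)C(C)(C)C)cc2)[C@@H]2[C@@](C)(CC1=O)[C@H](O[Si](C)(C)C(C)(C)C)C[C@@]2(O)C(C)C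
F9 | step 17 | C1-methyl C7 ketone (saturated at C1–C2, both C1 epimers) | CC1C[C@H](OC(=O)c2ccc(O[Si](C)(C)C(C)(C)C)cc2)[C@@H]2[C@@](C)(CC1=O)[C@H](O[Si](C)(C)C(C)(C)C)C[C@@]2(O)C(C)C
A1 | alternative 1 | 6-acetoxy-4-methyl-2H-pyran-3(6H)-one (acetal center racemic) | CC1=CC(OC(C)=O)OCC1=O
A2 | alternative 1 | 5-(menthyloxy)-4-methylfuran-2(5H)-one | CC1=CC(=O)O[C@H]1O[C@@H]2C[C@H](C)CC[C@H]2C(C)C
A3 | alternative 1 | exo oxygen-bridged cycloheptenone fused to the menthyloxy lactone (cis at C4/C5) | CC1=C[C@@H]2O[C@H](C1=O)[C@@]3(C)[C@H](O[C@@H]4C[C@H](C)CC[C@H]4C(C)C)OC(=O)[C@H]32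
A4 | alternative 2 | acyclic 1-chloro ketone with the tethered 2-(triethylsilyloxy)diene (C8 OTBS, C10 OTMS and isopropyl) | ClCC(=O)C[C@](O[Si](C)(C)C)(C(C)C)C[C@@H](O[Si](C)(C)C(C)(C)C)/C(C)=C/C(O[Si](CC)(CC)CC)=C/C
A5 | alternative 2 | trans-fused bicycle with C3 ketone, C6=C7 triethylsilyl enol ether and C1 methyl stereocenter | C[C@@H]1CC(=O)[C@@H]2[C@@](C)(C=C1O[Si](CC)(CC)CC)[C@H](O[Si](C)(C)C(C)(C)C)C[C@@]2(O[Si](C)(C)C)C(C)C
A6 | alternative 3 | 1-(4-benzyloxybut-2-en-2-yl)cyclobutan-1-ol carrying the silyloxybutynyl group at C4 and the triethylsilyloxy isopropyl carbon C10 (carbinol configuration and alkene geometry immaterial) | CC#C[C@H](O[Si](C)(C)C(C)(C)C)[C@@H]1C(O)(C(C)=CCOCc2ccccc2)C[C@@]1(O[Si](CC)(CC)CC)C(C)C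
A7 | alternative 3 | α-quaternary cyclopentanone (ring B) with the benzyloxyethyl chain and the alkynyl carbinol chain trans | CC#C[C@H](O[Si](C)(C)C(C)(C)C)[C@@H]1[C@@](C)(CCOCc2ccccc2)C(=O)C[C@@]1(O[Si](CC)(CC)CC)C(C)C
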